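From early times the substrate in both earlier runs fell as one exponential, so I took its constant from one reading each: 0.105 h⁻¹ in Monday's run at 25 °C and 1.35 h⁻¹ in Friday's at 44 °C, a barrier of 106 kJ mol⁻¹. Friday's intermediate A later decayed at 0.203 h⁻¹, slower than the substrate. I assumed that the later steps scale with temperature as the substrate does, which gives time–temperature superposition: Friday's run becomes a master curve. Ochre then runs at 0.600 and grey at 1.65, each figure being a clock factor, the Friday hours that pass in one hour of a flask.

| flask | substrate | capture agent | temperature | remark | time |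
|---|---|---|---|---|---|
| Monday's | 0.034 M | 2.5 mM | 25 °C | run made earlier |  |
| Friday's | 0.075 M | 2.5 mM | 44 °C | run made earlier |  |
| ochre | 0.050 M | 2.50 mM | 40 °C |  | 5.0 h |
| grey | 0.050 M | 2.50 mM | 48 °C |  | 5.0 h |

| run | time / h | intermediate B / % | intermediate C / % | target / % | substrate / % | intermediate A / % |
|---|---|---|---|---|---|---|
| Monday's | 1.33 | 0 | 0 | 1.5 | 86.5 | 12.1 |
| Monday's | 3.00 | 0.4 | 0 | 2.1 | 73.5 | 24.5 |
| Monday's | 4.00 | 1.0 | 1.1 | 3.0 | 64.8 | 31.0 |
| Monday's | 6.00 | 0.9 | 2.3 | 3.9 | 51.7 | 40.4 |
| Monday's | 8.00 | 1.2 | 2.5 | 5.4 | 42.1 | 48.7 |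
| Monday's | 10.0 | 0.9 | 4.2 | 5.9 | 34.9 | 55.0 |
| Friday's | 0.667 | 1.0 | 4.0 | 3.4 | 39.8 | 52.3 |
| Friday's | 1.33 | 4.2 | 8.8 | 5.5 | 15.0 | 65.8 |
| Friday's | 2.00 | 5.9 | 14.3 | 7.3 | 6.7 | 64.5 |
| Friday's | 3.00 | 9.5 | 20.2 | 9.2 | 1.6 | 56.3 |
| Friday's | 4.00 | 11.9 | 23.4 | 11.0 | 0.9 | 45.6 |
| Friday's | 5.00 | 13.8 | 26.7 | 13.1 | 0 | 37.5 |

(readings scatter by 0.5 percentage points)

1. which of these there is most of at the end, counted by the substrate in it, ochre (intermediate A / target / intermediate B / intermediate C)
2. which of these there is most of at the end, counted by the substrate in it, grey (intermediate A / target / intermediate B / intermediate C)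
3. how much there is at the end of the one of these that leads, in percent of the substrate charged: ochre
4. how much there is at the end of the one of these that leads, in percent of the substrate charged: grey

- what was read earlier has a scatter of 0.5 percentage points, one standard deviation
- a reading of intermediate C is of its free form alone

The ladder I reckoned for ochre was a substrate lifetime of 1.23 h, shorter than the 5.0 h asked, and an intermediate A lifetime of 8.21 h, longer than it. So I expected ochre to stop between the rungs, at 3.00 h of Friday's clock, where Friday read 56.3% of intermediate A against 20.2% of intermediate C. For grey I reckoned lifetimes of 0.449 h and 2.99 h, both shorter than 5.0 h, and its end lay at 8.23 h of Friday's clock, beyond Friday's last reading. Extending the decay gave me 19.4% of intermediate A there, and since Friday's last reading of free intermediate C, 26.7%, already stood above that, I expected intermediate C to lead in grey and, having no later reading, took that figure as my own.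

The forecast named intermediate A at 55% for ochre and intermediate C at 47% for grey, its words on the intermediate C of Friday's run being “Counting the missing material as C”, and its grey figure stood above mine.

Ochre gave intermediate A at 55.3%, and grey gave intermediate C at 26.8%, 20 percentage points below the forecast, with intermediate A behind it at 21.1%. Grey at 2.50 h lies at 4.12 h of Friday's clock, close to Friday's reading of 45.6% of intermediate A at 4.00 h, and grey then held 45.0%.

    substrate → target (k = 0.0550 h⁻¹, Ea = 93.0 kJ mol⁻¹)
    substrate → intermediate A (k = 0.780 h⁻¹, Ea = 107 kJ mol⁻¹)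
    intermediate A ⇌ intermediate B (K = 0.730, k = 0.0380 h⁻¹, Ea = 112 kJ mol⁻¹, ΔH = −3.00 kJ mol⁻¹)
    intermediate A → intermediate C (k = 0.100 h⁻¹, Ea = 104 kJ mol⁻¹)
    intermediate C ⇌ intermediate D (K = 0.250, k = 0.110 h⁻¹, Ea = 90.0 kJ mol⁻¹, ΔH = 3.00 kJ mol⁻¹)
    intermediate C → side product (k = 0.0350 h⁻¹, Ea = 113 kJ mol⁻¹)
    intermediate C → target (k = 0.0530 h⁻¹, Ea = 100 kJ mol⁻¹)
    capture agent + intermediate B → trapped intermediate (k = 2.00 M⁻¹ h⁻¹, Ea = 85.0 kJ mol⁻¹)
    (constants at 40 °C)

For ochre stopped at 2.0 h, the clock factor gives 1.20 h of Friday's clock, where Friday's readings interpolate to 63.1% of intermediate A. That flask held 64.0%.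

The data stem from a simulated flask from invented constants; scatter was added.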